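The synthesis rests on disconnecting the lactone ring between the carbonyl carbon C1 and the arene carbon C8a. An open-chain (R)-1-(3,5-dimethoxyphenyl)tridecan-2-ol, assembled from (S)-epichlorohydrin by two copper-catalysed Grignard openings, is converted in one operation into the 1-methoxyisochroman: a dialkoxycarbenium ion generated on O2 from trimethyl orthoformate is attacked by the arene (oxa-Pictet–Spengler closure). The step exploits that C8a of the benzo ring lies para to the C6 oxygen and ortho to the C8 oxygen, and that C8a and C5 are equivalent in the symmetric precursor. Oxidation to the lactone and a BCl3 step, steered by the peri C1=O/C8–OMe pair, complete the route.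

Key step: step 4

Remark: isochromanone numbering is used throughout (C1 carbonyl carbon, O2, C3 stereocentre, C4 benzylic CH2, C4a and C8a ring-fusion carbons, C5 to C8 the remaining benzo carbons).

**Step 1**
Reactants: 1 10-bromodecan-1-ol
Product: 2 benzyl 10-bromodecyl ether
Conditions: BnOC(=NH)CCl3 (1.3 equiv), TfOH (cat.), cyclohexane/CH2Cl2, rt
Reagents that add atoms: benzyl 2,2,2-trichloroacetimidate, ClC(Cl)(Cl)C(=N)OCc1ccccc1
Why: Acid-catalysed O-benzylation with a trichloroacetimidate protects the alcohol without base, so the primary bromide is not displaced in a Williamson side reaction.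

**Step 2**
Reactants: 3 1-bromo-3,5-dimethoxybenzene; 4 (S)-epichlorohydrin
Product: 7 (S)-2-(3,5-dimethoxybenzyl)oxirane, via aryl Grignard reagent 5 (not isolated), via chlorohydrin 6 (not isolated)
Conditions: Mg, THF; CuI (10 mol%), 4, THF, −40 → 0 °C; then NaOH, MeOH/H2O, rt
Reagents that add atoms: none
Why: Copper-catalysed Grignard opening of the epoxide of 4 at its unsubstituted carbon (SN2) gives chlorohydrin 6, and hydroxide then closes the new epoxide by intramolecular Williamson displacement of chloride; neither event touches the stereocentre, so (S)-4 is carried into (S)-7.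

**Step 3**
Reactants: 2 benzyl 10-bromodecyl ether; 7 (S)-2-(3,5-dimethoxybenzyl)oxirane
Product: 9 (R)-13-(benzyloxy)-1-(3,5-dimethoxyphenyl)tridecan-2-ol, via alkyl Grignard reagent 8 (not isolated)
Conditions: Mg, THF; CuI (10 mol%), 7, THF, −30 → 0 °C; aq. NH4Cl
Reagents that add atoms: none
Why: Copper-catalysed SN2 opening of the terminal epoxide at CH2 by the primary alkyl Grignard reagent forms the C–C bond without touching the carbinol carbon, so the configuration of 7 is retained (the descriptor becomes R only through the CIP priorities).

**Step 4**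
Reactants: 9 (R)-13-(benzyloxy)-1-(3,5-dimethoxyphenyl)tridecan-2-ol
Product: 11 (3R)-3-[11-(benzyloxy)undecyl]-1,6,8-trimethoxy-3,4-dihydro-1H-isochromene (mixture of C1 epimers), via mixed orthoformate 10 (not isolated)
Conditions: HC(OMe)3 (5 equiv), TMSOTf (0.2 equiv), CH2Cl2 (dilute), −20 → 0 °C; Et3N
Reagents that add atoms: trimethyl orthoformate, COC(OC)OC
Why: Acid-catalysed exchange gives mixed orthoformate 10, whose ionisation by TMSOTf produces a dialkoxycarbenium ion on O2 that is attacked by the ring carbon para to one methoxy group and ortho to the other (electrophilic aromatic substitution), and loss of a proton restores the arene and forms the C1–C8a bond. The closest known reaction type is the oxa-Pictet–Spengler cyclization of 2-arylethanols with acetals and orthoesters. The pyran ring closes in a 6-endo-trig mode on the oxocarbenium carbon. The new acetal stereocentre C1 is not controlled and need not be, because it becomes the carbonyl carbon in step 5, while C3 is not involved. The step needs site selectivity on the arene and suppression of intermolecular arylation: the two positions ortho to the side chain are equivalent in the 3,5-dimethoxyphenyl ring and the position between the methoxy groups cannot be reached through a six-membered transition state, and dilution, low temperature and excess orthoformate disfavour attack on a second molecule.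

**Step 5**
Reactants: 11 (3R)-3-[11-(benzyloxy)undecyl]-1,6,8-trimethoxy-3,4-dihydro-1H-isochromene
Product: 13 (R)-3-[11-(benzyloxy)undecyl]-6,8-dimethoxy-3,4-dihydro-1H-isochromen-1-one, via lactol 12 (not isolated)
Conditions: CrO3, aq. H2SO4 (Jones reagent), acetone, 0 °C
Reagents that add atoms: water, O
Why: Jones oxidation of a lactol ether: aqueous acid hydrolyses the cyclic acetal to lactol 12, which chromic acid oxidises to the lactone; the C3 stereocentre is remote from the reacting carbon and is not affected.

**Step 6**
Reactants: 13 (R)-3-[11-(benzyloxy)undecyl]-6,8-dimethoxy-3,4-dihydro-1H-isochromen-1-one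
Product: 14 (R)-8-hydroxy-3-(11-hydroxyundecyl)-6-methoxy-3,4-dihydro-1H-isochromen-1-one (CNP0140068.1)
Conditions: BCl3 (5 equiv), pentamethylbenzene (3 equiv), CH2Cl2, −78 → 0 °C; then H2O
Reagents that add atoms: none
Why: Lewis acid-mediated ether cleavage: BCl3 chelates between the lactone carbonyl and the peri C8 methoxy oxygen and cleaves only that methyl ether (the C6 methoxy group is not chelated), and it also cleaves the primary benzyl ether, the benzyl cation being trapped by pentamethylbenzene (Friedel–Crafts) instead of the electron-rich ring.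

**Compound list**
1 | 10-bromodecan-1-ol | OCCCCCCCCCCBr | starting material
2 | benzyl 10-bromodecyl ether | BrCCCCCCCCCCOCc1ccccc1 | intermediate
3 | 1-bromo-3,5-dimethoxybenzene | COc1cc(Br)cc(OC)c1 | starting material
4 | (S)-epichlorohydrin | ClC[C@@H]1CO1 | starting material
5 | 3,5-dimethoxyphenylmagnesium bromide | COc1cc(OC)cc([Mg]Br)c1 | intermediate
6 | (S)-1-chloro-3-(3,5-dimethoxyphenyl)propan-2-ol | COc1cc(OC)cc(C[C@H](O)CCl)c1 | intermediate
7 | (S)-2-(3,5-dimethoxybenzyl)oxirane | COc1cc(OC)cc(C[C@H]2CO2)c1 | intermediate
8 | [10-(benzyloxy)decyl]magnesium bromide | Br[Mg]CCCCCCCCCCOCc1ccccc1 | intermediate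
9 | (R)-13-(benzyloxy)-1-(3,5-dimethoxyphenyl)tridecan-2-ol | COc1cc(OC)cc(C[C@H](O)CCCCCCCCCCCOCc2ccccc2)c1 | intermediate
10 | (R)-13-(benzyloxy)-1-(3,5-dimethoxyphenyl)tridecan-2-yl dimethyl orthoformate | COc1cc(OC)cc(C[C@H](OC(OC)OC)CCCCCCCCCCCOCc2ccccc2)c1 | intermediate
11 | (3R)-3-[11-(benzyloxy)undecyl]-1,6,8-trimethoxy-3,4-dihydro-1H-isochromene (C1 epimers) | COc1cc(OC)c2c(c1)C[C@@H](CCCCCCCCCCCOCc1ccccc1)OC2OC | intermediate
12 | (3R)-3-[11-(benzyloxy)undecyl]-6,8-dimethoxy-3,4-dihydro-1H-isochromen-1-ol | COc1cc(OC)c2c(c1)C[C@@H](CCCCCCCCCCCOCc1ccccc1)OC2O | intermediate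
13 | (R)-3-[11-(benzyloxy)undecyl]-6,8-dimethoxy-3,4-dihydro-1H-isochromen-1-one | COc1cc(OC)c2c(c1)C[C@@H](CCCCCCCCCCCOCc1ccccc1)OC2=O | intermediate
14 | (R)-8-hydroxy-3-(11-hydroxyundecyl)-6-methoxy-3,4-dihydro-1H-isochromen-1-one | COc1cc(O)c2c(c1)C[C@@H](CCCCCCCCCCCO)OC2=O | target

**Step count and risk**
Total step count: 6. Longest linear sequence: 5 steps (steps 2, 3, 4, 5, 6 from compound 3; equally steps 1, 3, 4, 5, 6 from compound 1).

Steps most likely to fail:

1. Step 4 (key step). The product acetal may re-ionise to the stabilised isochromenylium ion and be captured by a second electron-rich ring (intermolecular arylation, oligomerisation). Alternatively the dialkoxycarbenium ion may be too weak an electrophile, so that the mixed orthoformate accumulates. Fallback, setting out from 9: bromination with NBS (MeCN, 0 °C) at the ring position ortho to the side chain should give (R)-13-(benzyloxy)-1-(2-bromo-3,5-dimethoxyphenyl)tridecan-2-ol F1. Methyl chloroformate and pyridine should convert it into (R)-13-(benzyloxy)-1-(2-bromo-3,5-dimethoxyphenyl)tridecan-2-yl methyl carbonate F2. Bromine–lithium exchange (t-BuLi, 2 equiv, THF, −78 °C) followed by Parham cyclization of the aryllithium onto the carbonate carbonyl, with loss of methoxide, should close the same C1–C8a bond at the lactone oxidation level. This returns to the route at 13 and bypasses 11 and step 5.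

2. Step 6. Selectivity may be lost in the double deprotection: excess Lewis acid may cleave the C6 methyl ether, the benzyl cation may alkylate the ring, or debenzylation may be incomplete at low temperature. Fallback, setting out from 13: hydrogenolysis (H2, Pd/C, EtOAc) should first remove the benzyl group to give (R)-3-(11-hydroxyundecyl)-6,8-dimethoxy-3,4-dihydro-1H-isochromen-1-one F3. BCl3 alone (CH2Cl2, −78 °C) then only has to effect the chelation-controlled demethylation at C8, returning to the route at 14.

3. Step 5. Chromic acid may over-oxidise the benzyl ether CH2 or the electron-rich ring before the lactone has formed. Fallback, setting out from 11: mild hydrolysis (AcOH/THF/H2O, rt) with isolation of lactol 12, then oxoammonium oxidation (TEMPO cat., PhI(OAc)2, CH2Cl2, rt), returning to the route at 13.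

**Further compounds**
F1 | step 4 | (R)-13-(benzyloxy)-1-(2-bromo-3,5-dimethoxyphenyl)tridecan-2-ol | COc1cc(OC)c(Br)c(C[C@H](O)CCCCCCCCCCCOCc2ccccc2)c1
F2 | step 4 | (R)-13-(benzyloxy)-1-(2-bromo-3,5-dimethoxyphenyl)tridecan-2-yl methyl carbonate | COc1cc(OC)c(Br)c(C[C@H](OC(=O)OC)CCCCCCCCCCCOCc2ccccc2)c1
F0 | step 5 | none | none
F3 | step 6 | (R)-3-(11-hydroxyundecyl)-6,8-dimethoxy-3,4-dihydro-1H-isochromen-1-one | COc1cc(OC)c2c(c1)C[C@@H](CCCCCCCCCCCO)OC2=O
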